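(The readings are calculated for an exercise; the scatter is artificial.)

The readings of this flask cannot give a chain length, for they show X and J and do not count chains.

in all of them: X 0.20 M; E 10 mM

| flask | remark | time |
|---|---|---|
| epsilon | the very flask that is asked about, followed so far |  |
| flask |  | 15 min |

epsilon run (percent of the X charged)

| time / min | J / % | X / % |
|---|---|---|
| 1.00 | 12.5 | 86.6 |
| 2.50 | 21.8 | 75.9 |
| 3.00 | 26.4 | 72.5 |
| 5.00 | 30.9 | 65.9 |

(scatter of a reading: 1 percentage point)

- whether the average number of monomer units in a chain (chains begun, living or dead) reaches 7.0 by 15 min (no / yes)
- average number of monomer units in a chain (chains begun, living or dead) at 15 min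

- the average divides the monomer in chains by the number of chains begun, living and dead together
- the earlier runs do not show the number of chains; that part of a forecast is a guess

My own reckoning holds the readings against the charge of E. In this flask 35.0% of the X charged is the break-even J, the J that gives a length of 7.0 if each E charged begins exactly one chain. The reading at 5.00 min, 30.9%, stands 4.1 percentage points below that. The J readings of this flask slow too: they rose 4.5 points over the 2.00 min up to the last reading, after 12.5% in the first 1.00 min. In this flask each E that begins no chain lowers the break-even J, and the readings do not count such E, so this reckoning leans to yes as a judgement and gives no length of its own.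

The forecast answers yes, with a length of 9, and says of the count: “The number of chains is not observed, so this part is a guess”.

The flask gives yes, with a length of 9.00 at 15 min.

    L + J → G (k = 0.103 /M/s)
    J + L → X + L, rate k2*[L] as long as [J] is above zero (k = 0.0285 /s)
    2 E → Z (k = 1.94 /M/s)
    X + E → L + J (k = 0.286 /M/s)
    X + L → J + L, rate k5*[L]*[X] (k = 0.445 /M/s)
    X → D (k = 3.76 × 10⁻⁶ /s)

In this flask the length of 7.0 is passed at 3.27 min, with 28.5% of the X reacted. At 15.0 min E, the limiting reagent and the first to run out, stands at 0%, and Z stands at 0.00120 M, with two E in each Z, which is 24.0% of the E charged. Counted on the E outside Z, the break-even J of this flask falls from 35.0% to 26.6%, against a J of 34.2%.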